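How much G stands in this flask at 8.0 min, and which change raises it most?

- dawn: X 0.25 M; L 2 equiv; the very flask that is asked about, followed so far
- flask: X 0.25 M; L 2.00 equiv; time 8.0 min

dawn run (percent of the X charged)

| time / s | G / % | X / % |
|---|---|---|
| 12.0 | 8.8 | 38.1 |
| 25.0 | 14.7 | 27.3 |
| 30.0 | 16.4 | 25.3 |
| 50.0 | 25.4 | 13.3 |
| 60.0 | 27.5 | 10.5 |

(readings scatter by 1 percentage point)

- X is a solid; its amount is given per volume of the solution
- at the start none of X is in solution

- ash: doubling the solubility of X, all else as stated
- birch: doubling the amount of L, all else as stated
- larch: doubling the dissolution coefficient of X, all else as stated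

- the G standing at 8.0 min, as a percentage of the X charged
- the change that raises the amount of G at 8.0 min, in percent of the X charged most ("none" if none brings more than 2 percentage points) (ash / birch / larch / none)
- amount of G at 8.0 min, in percent of the X charged, after birch

Two readers disagree. The first holds that, once the solid has dissolved, “the flask is a homogeneous second-order reaction”, with L spent on G. The forecast is that reader's: 85% (range 76% to 91%), birch as the best change, and 98% after it (range 94% to 100%).

The second holds that L also fades by another way. In the dawn run, the mean pace of G over the first 25.0 s is 1.61 times its pace from there to 60.0 s, a fall of 37.8%. Solid X still stands at 10.5% at that time, so dissolved X can be taken as near saturation, and the pace should follow L. Yet the G made by 60.0 s accounts for 13.8% of the L charged, less than that fall.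

I side with the second and reckon from both ends. The two stretches have midpoints 0.500 min apart, which gives a fading rate of 0.0158 s⁻¹, a reading that carries the scatter. Joining this to the G at 60.0 s gives 44.8% for the ceiling, the G that stands when the fading of L has run its course. By 8.0 min this fading leaves 0.0501% of L, so I expect about the ceiling, less than the forecast. While dissolved X stays near saturation and the fading rate holds, the ceiling goes with the L charged, so birch is my choice too, with 89.6% as its upper figure.

The flask gives 40.0%, with birch best at 69.1%.

    X ⇌ Q, rate k1*(cs1 - [Q]) while solid is left; crystals form when [Q] > cs1 (solubility = 0.120 M, k = 0.510 s⁻¹)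
    Q + L → G (k = 0.0330 M⁻¹ s⁻¹)
    2 X → D (k = 0.0490 M⁻¹ s⁻¹)
    L → J (k = 0.0150 s⁻¹)

L, the limiting reagent here, stands at 1.09% of its charge by 4.00 min, when G has reached 39.6% of the X charged. Its half-life into J alone is 0.77 min, against 3.1 min into G at 8.00 min; the first reader's view belongs to a flask where the half-life into J is far the longer of these two. The ceiling lay 4.8 percentage points above the result.

With 1.20 equiv of L, the ceiling scales to 26.9%. That flask gives 24.2%, with 0.011% of its L left.

Readings and results are calculated for substances that don't exist; scatter was added.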